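Target is the form in which a product molecule is born: by the steps thought possible it comes from reagent and intermediate A, and isomer of the product is reached through target.

| flask | substrate | reagent | remark | time |
|---|---|---|---|---|
| dawn | 0.70 M | 0.35 M | run made earlier |  |
| noon | 1.1 M | 0.35 M | run made earlier |  |
| winter | 0.50 M | 0.17 M | run made earlier |  |
| flask | 0.50 M | 0.350 M |  | 12 h |

| run | time / h | isomer of the product / % | target / % |
|---|---|---|---|
| dawn | 1.00 | 9.5 | 2.3 |
| dawn | 1.33 | 12.8 | 2.9 |
| dawn | 2.00 | 15.8 | 2.8 |
| dawn | 3.00 | 17.3 | 2.8 |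
| dawn | 5.00 | 18.4 | 2.9 |
| dawn | 8.00 | 19.4 | 2.5 |
| dawn | 12.0 | 19.5 | 2.7 |
| noon | 1.50 | 10.5 | 1.4 |
| noon | 3.00 | 12.0 | 1.9 |
| noon | 5.00 | 12.0 | 2.2 |
| noon | 6.00 | 12.5 | 1.6 |
| noon | 8.00 | 12.2 | 1.3 |
| noon | 10.0 | 12.5 | 1.8 |
| noon | 12.0 | 12.4 | 2.1 |
| winter | 1.00 | 6.0 | 1.5 |
| winter | 3.00 | 12.4 | 1.7 |
| winter | 6.00 | 13.1 | 1.8 |
| winter | 8.00 | 13.3 | 1.7 |
| winter | 12.0 | 13.0 | 1.9 |

(readings scatter by 0.3 percentage points)

- steps thought possible: reagent + intermediate B <-> intermediate D; reagent + intermediate B <-> intermediate C; substrate -> intermediate A; reagent + intermediate A -> target; reagent + intermediate A -> intermediate B; target <-> isomer of the product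

* ratio of isomer of the product to target at 25 min
* ratio of isomer of the product to target at 12 h
* which of isomer of the product and target there is more of at 12 h

Once born, the molecule flips between the two forms. Pooling the last two readings of dawn, noon and winter gives 7.09, the late ratio, isomer over target at the end of a run. A late product molecule is therefore found as isomer with a chance of 87.6 %. This is the thermodynamic side of kinetic against thermodynamic control.

Was one number enough? Taken apart, dawn, noon and winter read 7.48, 6.38 and 7.31. The last target reading of winter is 1.9 %, with a scatter of 0.3 percentage points, and the three ratios are here taken as one reading. The flask shares its substrate charge with winter and its reagent charge with dawn. At 12 h it should therefore stand near 7.09 and hold more isomer than target.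

Late, then, the number is enough, but it gives a split and not an amount. Early it fails: dawn reads 4.13 at 1.00 h, lower than the late ratio. My reckoning therefore places the flask at 25 min below that reading, without a closer value.

The forecast says 1.5 at 25 min and 7.1 at 12 h, with isomer of the product ahead, the late figure on the ground that “target and isomer equilibrate”.

The flask gives 1.56 at 25 min and 6.89 at 12 h. In it, isomer draws level with target at 0.276 h, earlier than 25 min. At 12 h the flask holds 3.75 % target, which the late ratio turns into 26.6 % isomer; the flask holds 25.8 %.

    reagent + intermediate B ⇌ intermediate D (K = 74.0 M⁻¹, k = 0.0240 M⁻¹ min⁻¹)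
    reagent + intermediate B ⇌ intermediate C (K = 2.70 M⁻¹, k = 0.0270 M⁻¹ min⁻¹)
    substrate → intermediate A (k = 0.0160 min⁻¹)
    reagent + intermediate A → target (k = 0.0340 M⁻¹ min⁻¹)
    reagent + intermediate A → intermediate B (k = 0.0390 M⁻¹ min⁻¹)
    target ⇌ isomer of the product (K = 6.90, k = 0.160 min⁻¹)

The neighbour charged with 0.88 M of reagent holds 5.89 % target at 12 h, which the late ratio turns into 41.8 % isomer. The computed neighbour holds 40.7 %, a ratio of 6.90.

The numbers in the tables come from a simulation for substances that don't exist, noise included.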